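## Retrosynthetic overview

1. Target ⇐ its tert-butyl ester; the diosphenol comes from SeO2 oxidation at C2 of a 4-methylene-3-ketone, made by Me2CuLi addition at C5 (cis fusion) and Mannich methylenation at C4 of a 7β-acetoxy-4-en-3-one.
2. The 7β-oxygen ⇐ 1,6-boration/oxidation of the 4,6-dien-3-one (chloranil); the (E)-enoate ⇐ Horner–Wadsworth–Emmons reaction on a 3-oxobutyl side chain.
3. Ring A ⇐ Robinson-type annulation (α-silyl vinyl ketone) on the regiospecific C10 enolate of the ring B ketone.
4. Key C9–C11 bond ⇐ conjugate addition of a masked 3-oxobutyl homoenolate (d3 Grignard reagent) to (R)-3,4-dimethylcyclohex-2-enone, creating the C9 quaternary centre trans to the C8 methyl.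
5. Ring order: ring B first (from 3,4-dimethylanisole by Birch reduction and enantioselective alkene isomerisation), ring A second.

Assumption: clerodane numbering is used (ring A = C1–C5, C10; ring B = C5–C10; side chain C11–C16; C17 = 8-CH3, C18 = CH2 on C4, C19 = 5-CH3, C20 = 9-CH3), and β is the face of the 5-CH3 of the target, so the target is 5β-CH3, 10β-H, 9β-side chain, 9α-CH3, 8α-CH3, 7β-OAc, i.e. (5S,7S,8S,9R,10R).

## Route

Step 1
Reactants: 1 3,4-dimethylanisole
Product: 3 3,4-dimethylcyclohex-3-en-1-one, via Birch diene 2 (not isolated)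
Conditions: Li, NH3(l), THF, t-BuOH, −78 to −33 °C; then oxalic acid, MeOH/H2O, 20 °C
Reagents that add atoms: water, O
Why: Birch reduction leaves both methyl groups on the surviving tetrasubstituted alkene, and mild enol ether hydrolysis gives the unconjugated, achiral β,γ-enone.

Step 2
Reactants: 3 3,4-dimethylcyclohex-3-en-1-one
Product: 4 (R)-3,4-dimethylcyclohex-2-en-1-one
Conditions: 9-amino-9-deoxy-epi-quinidine or 9-amino-9-deoxy-epi-quinine (10 mol %; whichever pseudo-enantiomer gives (R)-4), CF3CO2H (20 mol %), toluene, −25 °C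
Reagents that add atoms: none
Why: Primary-amine (iminium/dienamine) catalysed enantioselective alkene isomerisation: the chiral ammonium delivers the proton to one face of C8, setting the (R) centre as the alkene moves into conjugation.

Step 3
Reactants: 4 (R)-3,4-dimethylcyclohex-2-en-1-one, 5 2-(2-bromoethyl)-2-methyl-1,3-dioxolane
Product: 7 trimethyl{[(3S,4R)-3,4-dimethyl-3-[2-(2-methyl-1,3-dioxolan-2-yl)ethyl]cyclohex-1-en-1-yl]oxy}silane, via Grignard reagent 6 (not isolated)
Conditions: 5, Mg, THF, 20 °C; then 4, CuBr·SMe2 (10 mol %), Me3SiCl, HMPA, THF, −78 °C; Et3N, pentane work-up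
Reagents that add atoms: chlorotrimethylsilane, C[Si](C)(C)Cl
Why: Copper-catalysed, silyl-chloride-accelerated conjugate addition of a masked homoenolate (d3) Grignard reagent; axial attack anti to the pseudoaxial C8 methyl (axial because of A1,2 strain with the C9 methyl) puts the side chain β and creates the C9 quaternary centre (dr about 8:1 expected), while silylation stores the C5/C10 enolate regiospecifically.

Step 4
Reactants: 7 silyl enol ether from step 3, 8 3-(trimethylsilyl)but-3-en-2-one
Product: 12 14,15,18,19-tetranorclerod-4-ene-3,13-dione (10β-H; 8α-CH3; 9α-CH3), via lithium enolate 9 (not isolated), via silyl diketone 10 (not isolated), via ketal enone 11 (not isolated)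
Conditions: MeLi, THF, 0 °C; then 8, −78 to −20 °C; then KOH, MeOH, 60 °C; then 2 M HCl, THF, 20 °C
Reagents that add atoms: water, O
Why: Stork–Ganem variant of the Robinson annulation (regiospecific enolate, Michael addition, desilylation, aldol condensation) followed by ketal hydrolysis; C10 is set under thermodynamic control with C1 equatorial on the ring B chair that keeps the C8 methyl equatorial (about 4:1, still epimerisable and corrected finally in step 7).

Step 5
Reactants: 12 enone methyl ketone from step 4, 13 tert-butyl 2-(diethoxyphosphoryl)acetate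
Product: 14 tert-butyl 3-oxo-18,19-dinorcleroda-4,13E-dien-15-oate
Conditions: NaH, THF, 0 to 40 °C
Reagents that add atoms: none
Why: Horner–Wadsworth–Emmons olefination selective for the unhindered methyl ketone over the conjugated ring ketone, giving mainly the E enoate (about 5:1, separated by chromatography).

Step 6
Reactants: 14 enoate enone from step 5
Product: 15 tert-butyl 3-oxo-18,19-dinorcleroda-4,6,13E-trien-15-oate
Conditions: chloranil, t-BuOH, reflux
Reagents that add atoms: none
Why: Quinone dehydrogenation of a 4-en-3-one through its 3,5-dienol gives the linear 4,6-dien-3-one without touching any stereocentre.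

Step 7
Reactants: 15 dienone from step 6
Product: 18 tert-butyl 7β-hydroxy-3-oxo-18,19-dinorcleroda-4,13E-dien-15-oate, via allylic boronate 16 (not isolated), via unconjugated alcohol 17 (not isolated)
Conditions: B2pin2, CuCl (5 mol %), 1,3-bis(2,6-diisopropylphenyl)imidazolium chloride (5 mol %), NaOt-Bu (15 mol %), MeOH (2 equiv), THF, 0 °C; then 30% H2O2, pH 7 buffer, 0 °C; then NaOMe (0.2 equiv), MeOH, 0 to 20 °C
Reagents that add atoms: hydrogen peroxide, OO
Why: Proposed new method: copper–boryl 1,6-conjugate addition to a cyclic 4,6-dien-3-one (closest known reaction: Cu-catalysed δ-selective protoboration of acyclic dienones and dienoates); C5 is fully substituted so Cu–B adds at C7, from the β face anti to the axial 9α-methyl, oxidation with retention gives the 7β-alcohol, and the base returns the alkene to conjugation and drives C10 to the desired epimer (the other would place C11 and O7 syn-diaxial).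

Step 8
Reactants: 18 7β-hydroxy enone from step 7
Product: 19 tert-butyl 7β-acetoxy-3-oxo-18,19-dinorcleroda-4,13E-dien-15-oate
Conditions: Ac2O, pyridine, DMAP (cat.), CH2Cl2, 0 °C
Reagents that add atoms: acetic anhydride, CC(=O)OC(C)=O
Why: Nucleophile-catalysed acylation of the equatorial secondary alcohol under conditions too mild for vinylogous β-elimination.

Step 9
Reactants: 19 7β-acetoxy enone from step 8
Product: 23 tert-butyl 7β-acetoxy-3-oxocleroda-4(18),13E-dien-15-oate (5β-CH3; 10β-H), via lithium enolate 20 (not isolated), via Mannich base 21 (not isolated), via methiodide 22 (not isolated)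
Conditions: Me2CuLi (from MeLi and CuI), Et2O, −40 to 0 °C; then Me2N=CH2 I (Eschenmoser's salt), THF, −78 to 20 °C; then MeI, CH2Cl2, 20 °C; then aq. NaHCO3
Reagents that add atoms: lithium dimethylcuprate, [Li+].C[Cu-]C; dimethyl(methylidene)ammonium iodide, C[N+](C)=C.[I-]
Why: Cuprate conjugate addition, axial to ring A and syn to H-10 (the usual cis outcome for such octalones, here also anti to the axial 9α-methyl), sets the 5β-methyl quaternary centre, and the regiospecific C3/C4 enolate is methylenated by Mannich reaction, quaternisation and Hofmann-type elimination.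

Step 10
Reactants: 23 4-methylene 3-ketone from step 9
Product: 24 tert-butyl 7β-acetoxy-2-hydroxy-3-oxocleroda-1,4(18),13E-trien-15-oate
Conditions: SeO2, 1,4-dioxane, H2O (2 equiv), 80 °C
Reagents that add atoms: selenium dioxide, O=[Se]=O
Why: Riley oxidation at C2, the only enolisable α-position of the ketone, gives the 2,3-dione, which can enolise only towards C1 and so appears as the diosphenol.

Step 11
Reactants: 24 diosphenol tert-butyl ester from step 10
Product: 25 (13E)-7β-acetoxy-2-hydroxy-3-oxo-5β,10β-cleroda-1,4(18),13-trien-15-oic acid (target)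
Conditions: CF3CO2H, CH2Cl2, 0 to 20 °C
Reagents that add atoms: none
Why: Acidolysis of the tert-butyl ester (loss of isobutene) leaves the acetate, the diosphenol and the exocyclic enone intact.

## Compound list

1 | 3,4-dimethylanisole | COc1ccc(C)c(C)c1 | starting material
2 | 1-methoxy-4,5-dimethylcyclohexa-1,4-diene | COC1=CCC(C)=C(C)C1 | intermediate
3 | 3,4-dimethylcyclohex-3-en-1-one | O=C1CC(C)=C(C)CC1 | intermediate
4 | (R)-3,4-dimethylcyclohex-2-en-1-one | O=C1C=C(C)[C@H](C)CC1 | intermediate
5 | 2-(2-bromoethyl)-2-methyl-1,3-dioxolane | CC1(CCBr)OCCO1 | starting material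
6 | [2-(2-methyl-1,3-dioxolan-2-yl)ethyl]magnesium bromide | CC1(CC[Mg]Br)OCCO1 | intermediate
7 | trimethyl{[(3S,4R)-3,4-dimethyl-3-[2-(2-methyl-1,3-dioxolan-2-yl)ethyl]cyclohex-1-en-1-yl]oxy}silane | C[Si](C)(C)OC1=C[C@@](C)(CCC2(C)OCCO2)[C@H](C)CC1 | intermediate
8 | 3-(trimethylsilyl)but-3-en-2-one | CC(=O)C(=C)[Si](C)(C)C | starting material
9 | lithium (3S,4R)-3,4-dimethyl-3-[2-(2-methyl-1,3-dioxolan-2-yl)ethyl]cyclohex-1-en-1-olate | [Li]OC1=C[C@@](C)(CCC2(C)OCCO2)[C@H](C)CC1 | intermediate
10 | ring B ketone with a 3-oxo-2-(trimethylsilyl)butyl arm at C10 (10β-H; C2 epimers) | CC(=O)C(C[C@H]1C(=O)CC[C@@H](C)[C@]1(C)CCC1(C)OCCO1)[Si](C)(C)C | intermediate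
11 | 13,13-ethylenedioxy-14,15,18,19-tetranorclerod-4-en-3-one (10β-H; 8α-CH3; 9α-CH3) | O=C1C=C2CC[C@@H](C)[C@](C)(CCC3(C)OCCO3)[C@H]2CC1 | intermediate
12 | 14,15,18,19-tetranorclerod-4-ene-3,13-dione (10β-H; 8α-CH3; 9α-CH3) | O=C1C=C2CC[C@@H](C)[C@](C)(CCC(C)=O)[C@H]2CC1 | intermediate
13 | tert-butyl 2-(diethoxyphosphoryl)acetate | CCOP(=O)(CC(=O)OC(C)(C)C)OCC | starting material
14 | tert-butyl 3-oxo-18,19-dinorcleroda-4,13E-dien-15-oate | O=C1C=C2CC[C@@H](C)[C@](C)(CC/C(C)=C/C(=O)OC(C)(C)C)[C@H]2CC1 | intermediate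
15 | tert-butyl 3-oxo-18,19-dinorcleroda-4,6,13E-trien-15-oate | O=C1C=C2C=C[C@@H](C)[C@](C)(CC/C(C)=C/C(=O)OC(C)(C)C)[C@H]2CC1 | intermediate
16 | tert-butyl 3-oxo-7β-(4,4,5,5-tetramethyl-1,3,2-dioxaborolan-2-yl)-18,19-dinorcleroda-5,13E-dien-15-oate | O=C1CC2=C[C@H](B3OC(C)(C)C(C)(C)O3)[C@@H](C)[C@](C)(CC/C(C)=C/C(=O)OC(C)(C)C)[C@H]2CC1 | intermediate
17 | tert-butyl 7β-hydroxy-3-oxo-18,19-dinorcleroda-5,13E-dien-15-oate | O=C1CC2=C[C@H](O)[C@@H](C)[C@](C)(CC/C(C)=C/C(=O)OC(C)(C)C)[C@H]2CC1 | intermediate
18 | tert-butyl 7β-hydroxy-3-oxo-18,19-dinorcleroda-4,13E-dien-15-oate | O=C1C=C2C[C@H](O)[C@@H](C)[C@](C)(CC/C(C)=C/C(=O)OC(C)(C)C)[C@H]2CC1 | intermediate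
19 | tert-butyl 7β-acetoxy-3-oxo-18,19-dinorcleroda-4,13E-dien-15-oate | O=C1C=C2C[C@H](OC(C)=O)[C@@H](C)[C@](C)(CC/C(C)=C/C(=O)OC(C)(C)C)[C@H]2CC1 | intermediate
20 | lithium 3(4)-enolate of tert-butyl 7β-acetoxy-3-oxo-18-norclerod-13E-en-15-oate (5β-CH3) | C1=C(O[Li])CC[C@@H]2[C@@](C)(CC/C(C)=C/C(=O)OC(C)(C)C)[C@H](C)[C@@H](OC(C)=O)C[C@]12C | intermediate
21 | tert-butyl 7β-acetoxy-18-(dimethylamino)-3-oxoclerod-13E-en-15-oate (C4 epimers) | CN(C)CC1C(=O)CC[C@@H]2[C@@](C)(CC/C(C)=C/C(=O)OC(C)(C)C)[C@H](C)[C@@H](OC(C)=O)C[C@]12C | intermediate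
22 | N-methyl ammonium iodide of 21 | C[N+](C)(C)CC1C(=O)CC[C@@H]2[C@@](C)(CC/C(C)=C/C(=O)OC(C)(C)C)[C@H](C)[C@@H](OC(C)=O)C[C@]12C.[I-] | intermediate
23 | tert-butyl 7β-acetoxy-3-oxocleroda-4(18),13E-dien-15-oate | C=C1C(=O)CC[C@@H]2[C@@](C)(CC/C(C)=C/C(=O)OC(C)(C)C)[C@H](C)[C@@H](OC(C)=O)C[C@]12C | intermediate
24 | tert-butyl 7β-acetoxy-2-hydroxy-3-oxocleroda-1,4(18),13E-trien-15-oate | C=C1C(=O)C(O)=C[C@@H]2[C@@](C)(CC/C(C)=C/C(=O)OC(C)(C)C)[C@H](C)[C@@H](OC(C)=O)C[C@]12C | intermediate
25 | (13E)-7β-acetoxy-2-hydroxy-3-oxo-5β,10β-cleroda-1,4(18),13-trien-15-oic acid, (5S,7S,8S,9R,10R) | C=C1C(=O)C(O)=C[C@@H]2[C@@](C)(CC/C(C)=C/C(=O)O)[C@H](C)[C@@H](OC(C)=O)C[C@]12C | target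

## Step count and risks

Total step count: 11. Longest linear sequence: 11 steps, from 3,4-dimethylanisole (5, 8 and 13 are purchased).

Three steps most likely to fail:

Step 3 (quaternary centre and facial selectivity). A functionalised Grignard reagent may add sluggishly to the β,β-disubstituted enone or with a poor trans/cis ratio. Fallback, setting out from 4 and coming back at 7: make the same d3 nucleophile by hydrometalation instead. Hydrozirconation of 2-methyl-2-vinyl-1,3-dioxolane with Cp2Zr(H)Cl gives the alkylzirconocene chloride F1, which is added to 4 with CuCl/AgOTf, a chiral phosphoramidite ligand matched to the substrate bias, and Me3SiCl. The ligand, not only the ring, then controls the face, and the product is 7, which continues at step 4.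

Step 7 (C7 oxygenation). The 1,6-boration is unproven on this ring system; it could give the wrong face, touch the side-chain enoate, or the 7-hydroxy enone could eliminate during equilibration. Fallback, setting out from 15 and coming back at 17: epoxidise the electron-richer γ,δ-alkene with m-chloroperbenzoic acid from the open β face to give the 6β,7β-epoxy enone F2. Then cleave the C6–O bond reductively with SmI2 (THF/MeOH, −78 °C) through the dienolate. This gives 17, which is conjugated and equilibrated to 18 as in the last operation of step 7.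

Step 10 (diosphenol formation). SeO2 may also oxidise the allylic positions of the side-chain enoate or degrade the exocyclic enone. Fallback, setting out from 23 and coming back at 24: soft enolisation with Me3SiOTf/Et3N gives the 2-silyloxy diene F3. Rubottom oxidation with dimethyldioxirane gives the 2-hydroxy ketone F4. Dess–Martin periodinane then gives the 2,3-dione, which enolises to 24.

Further compounds
F1 | step 3 | chlorobis(cyclopentadienyl)[2-(2-methyl-1,3-dioxolan-2-yl)ethyl]zirconium | CC1(CC[Zr](Cl)(C2C=CC=C2)C2C=CC=C2)OCCO1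
F2 | step 7 | tert-butyl 6β,7β-epoxy-3-oxo-18,19-dinorcleroda-4,13E-dien-15-oate | O=C1C=C2[C@@H]3O[C@@H]3[C@@H](C)[C@](C)(CC/C(C)=C/C(=O)OC(C)(C)C)[C@H]2CC1
F3 | step 10 | tert-butyl 7β-acetoxy-3-(trimethylsilyloxy)cleroda-2,4(18),13E-trien-15-oate | C=C1C(O[Si](C)(C)C)=CC[C@@H]2[C@@](C)(CC/C(C)=C/C(=O)OC(C)(C)C)[C@H](C)[C@@H](OC(C)=O)C[C@]12C
F4 | step 10 | tert-butyl 7β-acetoxy-2-hydroxy-3-oxocleroda-4(18),13E-dien-15-oate (C2 epimers) | C=C1C(=O)C(O)C[C@@H]2[C@@](C)(CC/C(C)=C/C(=O)OC(C)(C)C)[C@H](C)[C@@H](OC(C)=O)C[C@]12C
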